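We have to decide which flask to run, and two chemists disagree on how to count the partner. Each step that uses partner uses one of it: on catalyst intermediate A it gives target, on catalyst intermediate B second product, and on precatalyst free catalyst and spent reagent.

| flask | starting material | second substrate | partner | precatalyst | remark | time |
|---|---|---|---|---|---|---|
| elm | 0.10 M | 0.050 M | 0.053 M | 5 mM | run made earlier |  |
| maple | 0.10 M | 0.050 M | 0.17 M | 5 mM | run made earlier |  |
| oak | 0.10 M | 0.038 M | 0.060 M | 5 mM | run made earlier |  |
| theta | 0.10 M | 0.100 M | 0.120 M | 15 mM |  | 4.0 h |
| alpha | 0.10 M | 0.0300 M | 0.200 M | 5.0 mM |  | 4.0 h |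
| eta | 0.10 M | 0.0120 M | 0.0600 M | 5.0 mM |  | 4.0 h |
| delta | 0.10 M | 0.0500 M | 0.0600 M | 5.0 mM |  | 4.0 h |
| epsilon | 0.050 M | 0.0500 M | 0.120 M | 5.0 mM |  | 4.0 h |
| beta | 0.050 M | 0.100 M | 0.0600 M | 8.0 mM |  | 4.0 h |

| run | time / h | target / % |
|---|---|---|
| elm | 0.667 | 3.8 |
| elm | 1.33 | 9.2 |
| elm | 2.00 | 17.3 |
| elm | 3.00 | 21.6 |
| maple | 0.333 | 6.7 |
| maple | 1.00 | 38.8 |
| maple | 2.00 | 73.3 |
| maple | 3.00 | 86.6 |
| oak | 0.250 | 0 |
| oak | 0.500 | 2.8 |
| oak | 1.33 | 15.1 |
| oak | 3.00 | 30.3 |

(readings scatter by 1 percentage point)

* all flasks from highest to lowest amount of target, in percent of the starting material charged, at 4.0 h (theta / alpha / eta / delta / epsilon / beta)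
* the amount of target, in percent of the starting material charged of the flask you put first, at 4.0 h
* the amount of target, in percent of the starting material charged of the flask you put last, at 4.0 h

- candidate steps: starting material + free catalyst <-> catalyst intermediate A; partner + catalyst intermediate A -> free catalyst + target; second substrate + free catalyst <-> catalyst intermediate B; partner + catalyst intermediate B -> free catalyst + second product; partner + precatalyst -> free catalyst + spent reagent
- no earlier run changes the charge of precatalyst; that part of a forecast is a guess

The first chemist, who made the forecast, counts speeds: second substrate “is consumed about 2.5 times faster per unit concentration than starting material”. The forecast puts the flasks as alpha > epsilon > eta > theta > delta > beta, with 95% at the top and 18% at the bottom.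

The second chemist counts demands. She defines the coverage φ as partner charged divided by the sum of starting material, second substrate and precatalyst charged, which is the partner needed to finish them at one each. Below one, partner is the limiting reagent. Taken in proportion to charge and to the end, the conversion equals φ.

She then freezes the shortfall from that. Oak's last reading, 30.3% at 3.00 h with φ of 0.420, gives the target per unit of coverage, g = 0.722. Elm, with φ of 0.342, reads a lower 0.632, so g carries that spread.

For beta, φ is 0.380, which lies between elm's and oak's. Her reckoning therefore gives 27.4%, higher than the forecast's figure. Theta has φ of 0.558 and eta 0.513, so she ranks theta above eta, against the forecast.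

She grants one region: eta, with second substrate at 0.0120 M, less than its 0.10 M of starting material, is where she leaves the call to the first view.

The flasks give alpha > epsilon > theta > eta > delta > beta; alpha, first, stands at 98.6%, and beta, last, at 27.1%.

    starting material + free catalyst ⇌ catalyst intermediate A (K = 17.0 /M, k = 17.0 /M/min)
    partner + catalyst intermediate A → free catalyst + target (k = 5.50 /M/min)
    second substrate + free catalyst ⇌ catalyst intermediate B (K = 55.0 /M, k = 3.80 /M/min)
    partner + catalyst intermediate B → free catalyst + second product (k = 29.0 /M/min)
    partner + precatalyst → free catalyst + spent reagent (k = 0.120 /M/min)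

Against that 27.1% stand the forecast's 18% and the 27.4% from g and φ. At 4.00 h beta's partner is down to 0.0162% of its charge, with 72.0% of the starting material still unbound. Eta, at 40.4% against the forecast's 40, is the ground the first view keeps. Now take beta with 0.40 M of second substrate: φ falls to 0.131, so g times φ is 9.46%, and that flask gives 8.63%.

The readings are simulated with constants of no real substance; noise was put on by code.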